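Ring B is not brought in as an arene: it is made from an open chain. In ring B the oxygen-bearing C3′ and the benzyl-bearing C4′ are neighbours, so the C3′–C4′ bond is disconnected to a carboxyl carbon and the terminus of a diene. Heating a (3Z,5E)-hepta-3,5-dienoic acid with acetic anhydride should give a dienylketene whose 6π electrocyclisation forms that bond and delivers ring B as its aryl acetate in one operation. The precursor carries the fully benzylated ring A on an ethyl arm at C3 and a 4-benzyloxyphenyl group at C7; its Z-trisubstituted alkene is set by two successive stereospecific cross-couplings on a 1,1-dichlorodiene.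

Key step: step 11

Remarks on the chemistry
- Numbering: ring A is the pentasubstituted ring (C1 ethylene bridge, C2 and C6 benzyl groups, C3 OH, C5 OMe). Ring B carries the bridge at C1′, OH at C3′ and the benzyl group at C4′. The dienoic acid is numbered C1 (carboxyl) to C7. ArA = 3-(benzyloxy)-2,6-bis[4-(benzyloxy)benzyl]-5-methoxyphenyl.
- Acid 20 and acetate 25 map atom for atom on the target (C1→C3′, C2→C2′, C3→C1′, C4→C6′, C5→C5′, C6→C4′, C7→benzylic CH2).
- Design choice: ring closure depends on the 3Z geometry of 20, so this geometry is fixed by cross-coupling on a 1,1-dichlorodiene. Moving a 2,4-dienoate out of conjugation by dienolate protonation was rejected, because deprotonation can occur at two γ-type sites and leaves the new C3=C4 geometry uncontrolled.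
- End game: the benzyl ethers are removed while ring B is still an aryl acetate, and the acetate is cleaved last.
- Assumption: compounds 1, 5, 8, 9, 12 and 17 are commercial.

**Ring A styrene (steps 1–4)**

Step 1
Reactants: 1 3-hydroxy-5-methoxybenzaldehyde
Product: 2 3-(benzyloxy)-5-methoxybenzaldehyde
Conditions: BnBr, K2CO3, DMF, rt
Reagents that add atoms: benzyl bromide, BrCc1ccccc1
Why: Williamson etherification of the only acidic OH should mask the ring A phenol as a benzyl ether that lasts until the final hydrogenolysis.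

Step 2
Reactants: 2 3-(benzyloxy)-5-methoxybenzaldehyde
Product: 3 3-(benzyloxy)-2,6-dibromo-5-methoxybenzaldehyde
Conditions: NBS (2.2 equiv), MeCN, 0 °C → rt, dark
Reagents that add atoms: N-bromosuccinimide, O=C1CCC(=O)N1Br
Why: Electrophilic aromatic bromination should occur at C2 and C6, each activated ortho/para by both alkoxy groups and less shielded than C4 (which lies between the two alkoxy groups), so bromine marks the two carbons that will carry the benzyl groups.

Step 3
Reactants: 3 3-(benzyloxy)-2,6-dibromo-5-methoxybenzaldehyde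
Product: 4 1-(benzyloxy)-2,4-dibromo-3-ethenyl-5-methoxybenzene
Conditions: Ph3PCH3Br, KOt-Bu, THF, 0 °C → rt
Reagents that add atoms: methyltriphenylphosphonium bromide, C[P+](c1ccccc1)(c1ccccc1)c1ccccc1.[Br-]
Why: Wittig methylenation of a non-enolisable aldehyde should convert the formyl group into the vinyl group (the future ethylene bridge) before any organozinc reagent is present.

Step 4
Reactants: 4 1-(benzyloxy)-2,4-dibromo-3-ethenyl-5-methoxybenzene; 5 4-(benzyloxy)benzyl chloride (2.6 equiv)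
Product: 7 1-(benzyloxy)-2,4-bis[4-(benzyloxy)benzyl]-3-ethenyl-5-methoxybenzene (ring A styrene), via 4-benzyloxybenzylzinc chloride 6 (not isolated)
Conditions: Zn dust, LiCl, THF, rt (5 → 6); then 4, Pd(OAc)2 (4 mol%), SPhos (8 mol%), THF, 50 °C
Reagents that add atoms: none
Why: Double Negishi coupling: the benzylic zinc chloride formed by LiCl-assisted zinc insertion should couple with both di-ortho-substituted aryl bromides under Pd(OAc)2/SPhos while the vinyl group and the ethers stay untouched.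

**Dichlorodiene (steps 5–7)**

Step 5
Reactants: 8 1-(benzyloxy)-4-bromobenzene; 9 allyl bromide
Product: 11 1-allyl-4-(benzyloxy)benzene, via 4-benzyloxyphenylmagnesium bromide 10 (not isolated)
Conditions: Mg, THF, reflux (8 → 10); then 9, 0 °C → rt
Reagents that add atoms: none
Why: Grignard formation followed by SN2 allylation should give the allylarene whose benzylic CH2 becomes the C4′ benzyl carbon.

Step 6
Reactants: 11 1-allyl-4-(benzyloxy)benzene; 12 (E)-but-2-enal (crotonaldehyde, 4 equiv)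
Product: 13 (2E)-4-[4-(benzyloxy)phenyl]but-2-enal
Conditions: second-generation Grubbs catalyst RuCl2(=CHPh)(H2IMes)(PCy3) (3 mol%), CH2Cl2, 40 °C
Reagents that add atoms: none
Why: Olefin cross-metathesis of a terminal allylarene with an excess of the electron-poor partner should give the E enal with loss of propene.

Step 7
Reactants: 13 (2E)-4-[4-(benzyloxy)phenyl]but-2-enal
Product: 14 1-(benzyloxy)-4-[(2E)-5,5-dichloropenta-2,4-dien-1-yl]benzene
Conditions: PPh3 (3 equiv), BrCCl3 (1.5 equiv), MeCN, 0 °C → rt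
Reagents that add atoms: bromotrichloromethane, ClC(Cl)(Cl)Br
Why: Wittig-type gem-dichloro-olefination should add the CCl2 carbon (future C3) under nearly neutral conditions, leaving the E alkene and the acidic benzylic/allylic CH2 alone.

**Assembly (steps 8–12)**

Step 8
Reactants: 7 ring A styrene; 14 1-(benzyloxy)-4-[(2E)-5,5-dichloropenta-2,4-dien-1-yl]benzene (1.2 equiv)
Product: 16 (3Z,5E)-7-[4-(benzyloxy)phenyl]-3-chloro-1-(ArA)hepta-3,5-diene (chlorine cis to C5), via ring A ethyl 9-BBN borane 15 (not isolated)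
Conditions: 9-BBN dimer, THF, 0 °C → rt (7 → 15); then 14, Pd2(dba)3 (2.5 mol%), Xantphos (5 mol%), aq. K3PO4, THF, 65 °C
Reagents that add atoms: none
Why: Anti-Markovnikov hydroboration followed by B-alkyl Suzuki–Miyaura coupling: zerovalent palladium inserts into the C–Cl bond of a 1,1-dichloroalkene that is trans to the C4 substituent, so the alkyl group should enter trans to the dienyl chain, and the remaining chloride (cis to C5, on a trisubstituted alkene) reacts far more slowly.

Step 9
Reactants: 16 (3Z,5E)-chlorodiene; 17 ethyl bromoacetate (2.5 equiv)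
Product: 19 ethyl (3Z,5E)-7-[4-(benzyloxy)phenyl]-3-[2-(ArA)ethyl]hepta-3,5-dienoate, via Reformatsky reagent BrZnCH2CO2Et 18 (not isolated)
Conditions: Zn dust (TMSCl-activated), THF, 40 °C (17 → 18); then 16, Pd(P(t-Bu)3)2 (5 mol%), THF, 60 °C
Reagents that add atoms: none
Why: Negishi-type coupling of a Reformatsky reagent with an alkenyl halide proceeds with retention, so the acetate arm should take the place of chlorine cis to C5 (3Z), and the neutral zinc enolate should not move the skipped diene into conjugation.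

Step 10
Reactants: 19 ethyl (3Z,5E)-dienoate
Product: 20 (3Z,5E)-7-[4-(benzyloxy)phenyl]-3-[2-(ArA)ethyl]hepta-3,5-dienoic acid
Conditions: LiOH·H2O (3 equiv), THF/MeOH/H2O, 0 °C → rt; then 1 M HCl to pH 3
Reagents that add atoms: lithium hydroxide, [Li+].[OH-]
Why: Saponification of an unhindered ethyl ester at low temperature should outrun γ-deprotonation, so the 3,5-diene position and both alkene geometries should be kept.

Step 11
Reactants: 20 (3Z,5E)-dienoic acid
Product: 25 2-[4-(benzyloxy)benzyl]-5-[2-(ArA)ethyl]phenyl acetate, via mixed anhydride 21 (not isolated), via dienylketene 22 (not isolated), via cyclohexadienone 23 (not isolated), via phenol 24 (not isolated)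
Conditions: Ac2O, NaOAc (anhydrous), 130 °C, N2
Reagents that add atoms: acetic anhydride, CC(=O)OC(C)=O
Why: Acetic anhydride should convert 20 into mixed anhydride 21, whose C2–H (α to the carbonyl and allylic to the diene) is removed by acetate, and loss of acetate then gives dienylketene 22. Ketene 22 is a hexatriene with a cumulated C1=C2 unit, and a thermal disrotatory 6π electrocyclisation should join C1 to C6 (C3′–C4′), closing the single new six-membered carbocycle as cyclohexa-2,4-dienone 23. Loss of the C6 proton aromatises 23 to phenol 24, which the anhydride acetylates to 25; the transient stereocentre at C6 is erased, so no stereocentre has to be controlled. The closest known reaction type is the benzannulation of hexa-3,5-dienoic acids and Stobbe half-esters with Ac2O/NaOAc. The step needs the ketene carbon and C5 cis on C3=C4 and the C7 substituent on the outside of the folding triene; the 3Z,5E geometry fixed in steps 8 and 9 secures both, and the placement of OAc at C3′, benzyl at C4′ and the bridge at C1′ follows from the chain connectivity alone.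

Step 12
Reactants: 25 ring B aryl acetate
Product: 27 2,4-bis(4-hydroxybenzyl)-3-{2-[3-hydroxy-4-(4-hydroxybenzyl)phenyl]ethyl}-5-methoxyphenol (target CNP0207338.0), via tetraphenol aryl acetate 26 (not isolated)
Conditions: H2 (1 atm), 10% Pd/C, THF/EtOAc, rt; filter, concentrate; then K2CO3 (0.3 equiv), MeOH, N2, rt; then AcOH
Reagents that add atoms: none
Why: Hydrogenolysis over Pd/C should cleave the four O-benzyl ethers while the aryl acetate, the diarylmethane C–C bonds, the bibenzyl bridge and the methyl ether are inert, and base-catalysed transesterification with methanol under nitrogen should then free the ring B phenol of 26.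

**Compound list**

1 | 3-hydroxy-5-methoxybenzaldehyde | COc1cc(O)cc(C=O)c1 | starting material
2 | 3-(benzyloxy)-5-methoxybenzaldehyde | COc1cc(OCc2ccccc2)cc(C=O)c1 | intermediate
3 | 3-(benzyloxy)-2,6-dibromo-5-methoxybenzaldehyde | COc1cc(OCc2ccccc2)c(Br)c(C=O)c1Br | intermediate
4 | 1-(benzyloxy)-2,4-dibromo-3-ethenyl-5-methoxybenzene | COc1cc(OCc2ccccc2)c(Br)c(C=C)c1Br | intermediate
5 | 4-(benzyloxy)benzyl chloride | ClCc1ccc(OCc2ccccc2)cc1 | starting material
6 | [4-(benzyloxy)benzyl]zinc chloride | Cl[Zn]Cc1ccc(OCc2ccccc2)cc1 | intermediate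
7 | 1-(benzyloxy)-2,4-bis[4-(benzyloxy)benzyl]-3-ethenyl-5-methoxybenzene (ring A styrene) | COc1cc(OCc2ccccc2)c(Cc2ccc(OCc3ccccc3)cc2)c(C=C)c1Cc1ccc(OCc2ccccc2)cc1 | intermediate
8 | 1-(benzyloxy)-4-bromobenzene | Brc1ccc(OCc2ccccc2)cc1 | starting material
9 | allyl bromide | C=CCBr | starting material
10 | [4-(benzyloxy)phenyl]magnesium bromide | Br[Mg]c1ccc(OCc2ccccc2)cc1 | intermediate
11 | 1-allyl-4-(benzyloxy)benzene | C=CCc1ccc(OCc2ccccc2)cc1 | intermediate
12 | (E)-but-2-enal (crotonaldehyde) | C/C=C/C=O | starting material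
13 | (2E)-4-[4-(benzyloxy)phenyl]but-2-enal | O=C/C=C/Cc1ccc(OCc2ccccc2)cc1 | intermediate
14 | 1-(benzyloxy)-4-[(2E)-5,5-dichloropenta-2,4-dien-1-yl]benzene | ClC(Cl)=C/C=C/Cc1ccc(OCc2ccccc2)cc1 | intermediate
15 | 9-[2-(ArA)ethyl]-9-borabicyclo[3.3.1]nonane | COc1cc(OCc2ccccc2)c(Cc2ccc(OCc3ccccc3)cc2)c(CCB2C3CCCC2CCC3)c1Cc1ccc(OCc2ccccc2)cc1 | intermediate
16 | (3Z,5E)-7-[4-(benzyloxy)phenyl]-3-chloro-1-(ArA)hepta-3,5-diene | COc1cc(OCc2ccccc2)c(Cc2ccc(OCc3ccccc3)cc2)c(CC/C(Cl)=C/C=C/Cc2ccc(OCc3ccccc3)cc2)c1Cc1ccc(OCc2ccccc2)cc1 | intermediate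
17 | ethyl bromoacetate | CCOC(=O)CBr | starting material
18 | (2-ethoxy-2-oxoethyl)zinc bromide | CCOC(=O)C[Zn]Br | intermediate
19 | ethyl (3Z,5E)-7-[4-(benzyloxy)phenyl]-3-[2-(ArA)ethyl]hepta-3,5-dienoate | CCOC(=O)C/C(CCc1c(Cc2ccc(OCc3ccccc3)cc2)c(OCc2ccccc2)cc(OC)c1Cc1ccc(OCc2ccccc2)cc1)=C\C=C\Cc1ccc(OCc2ccccc2)cc1 | intermediate
20 | (3Z,5E)-7-[4-(benzyloxy)phenyl]-3-[2-(ArA)ethyl]hepta-3,5-dienoic acid | OC(=O)C/C(CCc1c(Cc2ccc(OCc3ccccc3)cc2)c(OCc2ccccc2)cc(OC)c1Cc1ccc(OCc2ccccc2)cc1)=C\C=C\Cc1ccc(OCc2ccccc2)cc1 | intermediate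
21 | acetic (3Z,5E)-7-[4-(benzyloxy)phenyl]-3-[2-(ArA)ethyl]hepta-3,5-dienoic anhydride | CC(=O)OC(=O)C/C(CCc1c(Cc2ccc(OCc3ccccc3)cc2)c(OCc2ccccc2)cc(OC)c1Cc1ccc(OCc2ccccc2)cc1)=C\C=C\Cc1ccc(OCc2ccccc2)cc1 | intermediate
22 | (3Z,5E)-7-[4-(benzyloxy)phenyl]-3-[2-(ArA)ethyl]hepta-1,3,5-trien-1-one (dienylketene) | O=C=C/C(CCc1c(Cc2ccc(OCc3ccccc3)cc2)c(OCc2ccccc2)cc(OC)c1Cc1ccc(OCc2ccccc2)cc1)=C\C=C\Cc1ccc(OCc2ccccc2)cc1 | intermediate
23 | 6-[4-(benzyloxy)benzyl]-3-[2-(ArA)ethyl]cyclohexa-2,4-dien-1-one (racemic at C6) | O=C1C=C(CCc2c(Cc3ccc(OCc4ccccc4)cc3)c(OCc3ccccc3)cc(OC)c2Cc2ccc(OCc3ccccc3)cc2)C=CC1Cc1ccc(OCc2ccccc2)cc1 | intermediate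
24 | 2-[4-(benzyloxy)benzyl]-5-[2-(ArA)ethyl]phenol | Oc1cc(CCc2c(Cc3ccc(OCc4ccccc4)cc3)c(OCc3ccccc3)cc(OC)c2Cc2ccc(OCc3ccccc3)cc2)ccc1Cc1ccc(OCc2ccccc2)cc1 | intermediate
25 | 2-[4-(benzyloxy)benzyl]-5-[2-(ArA)ethyl]phenyl acetate | CC(=O)Oc1cc(CCc2c(Cc3ccc(OCc4ccccc4)cc3)c(OCc3ccccc3)cc(OC)c2Cc2ccc(OCc3ccccc3)cc2)ccc1Cc1ccc(OCc2ccccc2)cc1 | intermediate
26 | 5-{2-[3-hydroxy-2,6-bis(4-hydroxybenzyl)-5-methoxyphenyl]ethyl}-2-(4-hydroxybenzyl)phenyl acetate (tetraphenol aryl acetate) | CC(=O)Oc1cc(CCc2c(Cc3ccc(O)cc3)c(O)cc(OC)c2Cc2ccc(O)cc2)ccc1Cc1ccc(O)cc1 | intermediate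
27 | 2,4-bis(4-hydroxybenzyl)-3-{2-[3-hydroxy-4-(4-hydroxybenzyl)phenyl]ethyl}-5-methoxyphenol (CNP0207338.0) | COc1cc(O)c(Cc2ccc(O)cc2)c(CCc2ccc(Cc3ccc(O)cc3)c(O)c2)c1Cc1ccc(O)cc1 | target

**Step count and risks**

Total step count: 12. Longest linear sequence: 9 steps (1, 2, 3, 4, 8, 9, 10, 11, 12).

Steps most likely to fail:

1. Step 11 (ring closure). The ketene may be diverted before it cyclises, by dimerisation or by re-addition of acetate followed by migration of the diene into conjugation, or the C3=C4 bond may isomerise from Z to E so that the termini cannot meet. Fallback: ring B is taken from an arene and the bridge is made by cross-coupling. The fallback sets out from styrene 7 (as its borane 15) and Grignard reagent 10 and comes back at target 27. Addition of 10 (excess, THF, 0 °C) to commercial 4-bromo-2-hydroxybenzaldehyde should give [4-(benzyloxy)phenyl](4-bromo-2-hydroxyphenyl)methanol F1. Ionic hydrogenation (Et3SiH, CF3CO2H, CH2Cl2, 0 °C) should then give 2-[4-(benzyloxy)benzyl]-5-bromophenol F2. B-alkyl Suzuki–Miyaura coupling of F2 with 15 (PdCl2(dppf), aq. K3PO4, THF, 65 °C) should give phenol 24, and hydrogenolysis of its four benzyl ethers (H2, 10% Pd/C, THF/EtOAc, rt) should give 27 directly.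

2. Step 9 (acetate arm). Oxidative addition into the hindered trisubstituted C–Cl bond may be slow, the alkene geometry may leak at the alkenylpalladium stage, or the zinc enolate may self-condense. Fallback: the polarity of the C2–C3 bond formation is reversed. The fallback sets out from 16 and comes back at 19. Miyaura borylation (B2pin2, Pd2(dba)3, XPhos, KOAc, dioxane, 90 °C) should give, with retention, 2-[(3E,5E)-7-[4-(benzyloxy)phenyl]-1-(ArA)hepta-3,5-dien-3-yl]-4,4,5,5-tetramethyl-1,3,2-dioxaborolane F3 (boron cis to C5; the descriptor changes only through priority rules). Suzuki–Miyaura coupling of F3 with ethyl bromoacetate 17 (Pd(OAc)2, P(o-tol)3, K3PO4, THF/H2O, rt) should give 19.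

3. Step 8 (mono-alkylation). Coupling may occur at both C–Cl bonds, the trans selectivity may erode, or the alkylborane may be lost by protodeboronation or β-hydride elimination under aqueous base. Fallback: a preformed alkylzinc is used in a base-free Negishi mono-alkylation. The fallback sets out from 7 and comes back at 16. Hydroboration–oxidation (9-BBN, THF; then NaOH, H2O2) should give 2-(ArA)ethanol F4. Appel iodination (I2, PPh3, imidazole, CH2Cl2) should give 1-iodo-2-(ArA)ethane F5. Zinc insertion (Zn dust, LiCl, THF, 40 °C) should give [2-(ArA)ethyl]zinc iodide F6, and its trans-selective coupling with 14 (PdCl2(DPEphos), THF/DMF, rt) should give 16.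

Further compounds
F1 | step 11 | [4-(benzyloxy)phenyl](4-bromo-2-hydroxyphenyl)methanol (racemic) | OC(c1ccc(OCc2ccccc2)cc1)c1ccc(Br)cc1O
F2 | step 11 | 2-[4-(benzyloxy)benzyl]-5-bromophenol | Oc1cc(Br)ccc1Cc1ccc(OCc2ccccc2)cc1
F3 | step 9 | 2-[(3E,5E)-7-[4-(benzyloxy)phenyl]-1-(ArA)hepta-3,5-dien-3-yl]-4,4,5,5-tetramethyl-1,3,2-dioxaborolane | COc1cc(OCc2ccccc2)c(Cc2ccc(OCc3ccccc3)cc2)c(CC/C(B2OC(C)(C)C(C)(C)O2)=C/C=C/Cc2ccc(OCc3ccccc3)cc2)c1Cc1ccc(OCc2ccccc2)cc1
F4 | step 8 | 2-(ArA)ethanol | COc1cc(OCc2ccccc2)c(Cc2ccc(OCc3ccccc3)cc2)c(CCO)c1Cc1ccc(OCc2ccccc2)cc1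
F5 | step 8 | 1-iodo-2-(ArA)ethane | COc1cc(OCc2ccccc2)c(Cc2ccc(OCc3ccccc3)cc2)c(CCI)c1Cc1ccc(OCc2ccccc2)cc1
F6 | step 8 | [2-(ArA)ethyl]zinc iodide | COc1cc(OCc2ccccc2)c(Cc2ccc(OCc3ccccc3)cc2)c(CC[Zn]I)c1Cc1ccc(OCc2ccccc2)cc1
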